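**Plan**

1. The tetrahydrofuran is numbered O1, C2 to C5, with C5 the aryl carbon whose aryl group is cis to the CH2OH on C4. The target is then (2S,3R,4R,5R): 2,5-cis, 4,5-cis, 3,4-trans, 2,3-trans.
2. Enabling feature: C5 is benzylic to a para-oxygenated aryl ring (donor). C3 lies 1,3 to it and can carry two esters (acceptor), and O1-C2 is a masked aryl aldehyde C=O. The ring is therefore an aldehyde inserted into a donor-acceptor cyclopropane whose C3-C5 bond is absent from the target.
3. Retrosynthesis: a second ester is added at C3 and O1-C5 and C2-C3 are cut, giving O-benzylvanillin and a trans-2-aryl-3-(benzyloxymethyl)cyclopropane-1,1-diester. Cutting C3-C4 and the extra C3-C5 bond then gives O-benzylconiferaldehyde and dimethyl bromomalonate.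
4. Forward: the cyclopropane ring is built first and the tetrahydrofuran ring arises from it in one (3+2) annulation. One ester is then removed, the other is reduced, and three benzyl groups are taken off.
5. Stereochemistry: C4 and the aryl carbon come from an (S)-diphenylprolinol silyl ether-catalysed cyclopropanation. The aryl carbon is inverted in the annulation, so trans on the three-membered ring becomes 4,5-cis. C2 follows from a 2,5-cis envelope closure, and C3 is set by thermodynamic equilibration of the monoester.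

Key step: step 4

**Step 1**
Reactants: 1 coniferaldehyde, (E)-3-(4-hydroxy-3-methoxyphenyl)prop-2-enal
Product: 2 (E)-3-(4-benzyloxy-3-methoxyphenyl)prop-2-enal
Conditions: BnBr, K2CO3, DMF, rt
Reagents that add atoms: benzyl bromide, BrCc1ccccc1
Why: Williamson etherification of the only acidic site, the phenol, with a primary benzylic bromide should leave the enal untouched at room temperature and creates no stereocentre.

**Step 2**
Reactants: 2 (E)-3-(4-benzyloxy-3-methoxyphenyl)prop-2-enal; 3 dimethyl bromomalonate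
Product: 4 dimethyl (2S,3R)-2-(4-benzyloxy-3-methoxyphenyl)-3-formylcyclopropane-1,1-dicarboxylate
Conditions: (S)-α,α-diphenylprolinol trimethylsilyl ether (20 mol %), 2,6-lutidine (1.1 equiv), CH2Cl2, 0 °C to rt
Reagents that add atoms: none
Why: In this organocatalytic Michael-initiated ring closure (iminium-enamine cascade) the CPh2(OSiMe3) group shields the Re face at Cβ of the E, s-trans iminium ion, so the bromomalonate adds to the Si face and fixes the aryl carbon as S, and the enamine then displaces bromide in a 3-exo-tet alkylation that places formyl trans to aryl (3R), with 2,6-lutidine only taking up HBr.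

**Step 3**
Reactants: 4 dimethyl (2S,3R)-2-(4-benzyloxy-3-methoxyphenyl)-3-formylcyclopropane-1,1-dicarboxylate
Product: 5 dimethyl (2S,3R)-2-(4-benzyloxy-3-methoxyphenyl)-3-(benzyloxymethyl)cyclopropane-1,1-dicarboxylate
Conditions: BnOSiMe3 (1.2 equiv), Et3SiH (1.2 equiv), TMSOTf (10 mol %), CH2Cl2, −78 °C
Reagents that add atoms: benzyloxytrimethylsilane, C[Si](C)(C)OCc1ccccc1
Why: In this silane reductive etherification TMSOTf converts the aldehyde and BnOSiMe3 into the O-benzyl oxocarbenium ion, which Et3SiH reduces at low temperature, so the ether forms without ever releasing the alkoxide that would lactonise onto the cis ester, and both ring stereocentres are spectators.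

**Step 4**
Reactants: 5 dimethyl (2S,3R)-2-(4-benzyloxy-3-methoxyphenyl)-3-(benzyloxymethyl)cyclopropane-1,1-dicarboxylate; 6 4-benzyloxy-3-methoxybenzaldehyde (O-benzylvanillin)
Product: 8 dimethyl (2R,4R,5R)-2,5-bis(4-benzyloxy-3-methoxyphenyl)-4-(benzyloxymethyl)tetrahydrofuran-3,3-dicarboxylate, via oxocarbenium-malonate zwitterion 7 (not isolated)
Conditions: AlCl3 (10 mol %), 6 (2 equiv), CH2Cl2, −20 °C to 0 °C
Reagents that add atoms: none
Why: AlCl3 is chelated by the geminal diester of 5 and polarises the C1-C2 cyclopropane bond (the future C3/C5 pair), the 4-alkoxyaryl group stabilising the developing benzylic charge, and the carbonyl oxygen of 6 attacks that carbon from the rear of the tight ion pair in an SN2-like opening (O1-C5) to give zwitterion 7. The malonate carbon of 7 then adds to the oxocarbenium carbon (C2-C3), closing the tetrahydrofuran ring in an aldol-type step that is formally 5-(enolexo)-endo-trig, because O1 and C2 both end up in the ring, a mode that is routine for cationic C=O+ acceptors. The closest known reaction type is the Lewis acid-catalysed (3+2) annulation of 2-arylcyclopropane-1,1-diesters, trans-2-aryl-3-alkyl members included, with aryl aldehydes to give 2,5-cis-tetrahydrofurans. C5 is controlled by inversion of the (2S) cyclopropane carbon, which turns the trans aryl/CH2OBn pair into the 4,5-cis pair (5R), C4 is carried over untouched (4R), and C2 is set by an envelope transition state with both aryl groups pseudoequatorial, hence 2,5-cis (2R in 8 and 2S later through a priority change only). The step needs cleavage of C1-C2 and not C1-C3, which the aryl donor on C2 secures against the donor-free, inductively deactivated CH2OBn carbon, and it needs capture faster than ion-pair separation, which the electron-rich and strongly nucleophilic aldehyde 6, the catalytic Lewis acid and the low temperature should provide. Because C4 is never touched, any leakage would cost diastereomeric purity at C5 only and not enantiomeric purity.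

**Step 5**
Reactants: 8 dimethyl (2R,4R,5R)-2,5-bis(4-benzyloxy-3-methoxyphenyl)-4-(benzyloxymethyl)tetrahydrofuran-3,3-dicarboxylate
Product: 10 methyl (2S,3S,4R,5R)-2,5-bis(4-benzyloxy-3-methoxyphenyl)-4-(benzyloxymethyl)tetrahydrofuran-3-carboxylate, via all-cis C3-epimeric monoester 9 (not isolated)
Conditions: LiCl (3 equiv), H2O (3 equiv), DMSO, 150 °C
Reagents that add atoms: none
Why: In the Krapcho dealkoxycarbonylation chloride demethylates one ester, CO2 is lost and the enolate should be protonated first from the open face to give the crowded all-cis ester 9, which the hot, weakly basic medium epimerises through the same enolate to 10, the thermodynamic isomer with the C3 ester trans to both the C2 aryl group and the C4 side chain.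

**Step 6**
Reactants: 10 methyl (2S,3S,4R,5R)-2,5-bis(4-benzyloxy-3-methoxyphenyl)-4-(benzyloxymethyl)tetrahydrofuran-3-carboxylate
Product: 11 [(2S,3R,4R,5R)-2,5-bis(4-benzyloxy-3-methoxyphenyl)-4-(benzyloxymethyl)tetrahydrofuran-3-yl]methanol
Conditions: LiAlH4, THF, 0 °C to rt; aqueous work-up
Reagents that add atoms: none
Why: LiAlH4 reduction of the ester to the primary alcohol leaves benzyl ethers, aryl methyl ethers and the ring ether alone and removes the last epimerisable position, locking C3 (the descriptor changes by priority only).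

**Step 7**
Reactants: 11 [(2S,3R,4R,5R)-2,5-bis(4-benzyloxy-3-methoxyphenyl)-4-(benzyloxymethyl)tetrahydrofuran-3-yl]methanol
Product: 12 (2S,3R,4R,5R)-2,5-bis(4-hydroxy-3-methoxyphenyl)-3,4-bis(hydroxymethyl)tetrahydrofuran (target)
Conditions: H2 (1 atm), 10% Pd/C, EtOAc-MeOH, rt, stopped after uptake of three equivalents
Reagents that add atoms: none
Why: Catalytic hydrogenolysis under neutral conditions should cleave the two aryl benzyl ethers and the primary alkyl benzyl ether well before the secondary, hindered benzylic C-O bonds of the ring, and it touches no stereocentre.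

**Compound list**

1 | coniferaldehyde, (E)-3-(4-hydroxy-3-methoxyphenyl)prop-2-enal | COc1cc(/C=C/C=O)ccc1O | starting material
2 | (E)-3-(4-benzyloxy-3-methoxyphenyl)prop-2-enal | COc1cc(/C=C/C=O)ccc1OCc1ccccc1 | intermediate
3 | dimethyl bromomalonate | COC(=O)C(Br)C(=O)OC | starting material
4 | dimethyl (2S,3R)-2-(4-benzyloxy-3-methoxyphenyl)-3-formylcyclopropane-1,1-dicarboxylate (aryl and formyl trans) | COC(=O)C1(C(=O)OC)[C@H](c2ccc(OCc3ccccc3)c(OC)c2)[C@H]1C=O | intermediate
5 | dimethyl (2S,3R)-2-(4-benzyloxy-3-methoxyphenyl)-3-(benzyloxymethyl)cyclopropane-1,1-dicarboxylate (aryl and CH2OBn trans) | COC(=O)C1(C(=O)OC)[C@H](c2ccc(OCc3ccccc3)c(OC)c2)[C@H]1COCc4ccccc4 | intermediate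
6 | 4-benzyloxy-3-methoxybenzaldehyde (O-benzylvanillin) | COc1cc(C=O)ccc1OCc1ccccc1 | starting material
7 | oxocarbenium-malonate zwitterion, aldehyde oxygen bonded to the inverted benzylic carbon (not isolated) | COC(=O)[C-](C(=O)OC)[C@H](COCc1ccccc1)[C@H](c1ccc(OCc2ccccc2)c(OC)c1)[O+]=Cc1ccc(OCc2ccccc2)c(OC)c1 | intermediate
8 | dimethyl (2R,4R,5R)-2,5-bis(4-benzyloxy-3-methoxyphenyl)-4-(benzyloxymethyl)tetrahydrofuran-3,3-dicarboxylate (2,5-cis, 4,5-cis) | COc1cc([C@H]2O[C@@H](c3ccc(OCc4ccccc4)c(OC)c3)[C@@H](COCc4ccccc4)C2(C(=O)OC)C(=O)OC)ccc1OCc1ccccc1 | intermediate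
9 | methyl (2S,3R,4R,5R)-2,5-bis(4-benzyloxy-3-methoxyphenyl)-4-(benzyloxymethyl)tetrahydrofuran-3-carboxylate, all-cis C3 epimer (not isolated) | COc1cc([C@H]2O[C@@H](c3ccc(OCc4ccccc4)c(OC)c3)[C@@H](COCc4ccccc4)[C@H]2C(=O)OC)ccc1OCc1ccccc1 | intermediate
10 | methyl (2S,3S,4R,5R)-2,5-bis(4-benzyloxy-3-methoxyphenyl)-4-(benzyloxymethyl)tetrahydrofuran-3-carboxylate (ester trans to both neighbours) | COc1cc([C@H]2O[C@@H](c3ccc(OCc4ccccc4)c(OC)c3)[C@@H](COCc4ccccc4)[C@@H]2C(=O)OC)ccc1OCc1ccccc1 | intermediate
11 | [(2S,3R,4R,5R)-2,5-bis(4-benzyloxy-3-methoxyphenyl)-4-(benzyloxymethyl)tetrahydrofuran-3-yl]methanol | COc1cc([C@H]2O[C@@H](c3ccc(OCc4ccccc4)c(OC)c3)[C@@H](COCc4ccccc4)[C@@H]2CO)ccc1OCc1ccccc1 | intermediate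
12 | (2S,3R,4R,5R)-2,5-bis(4-hydroxy-3-methoxyphenyl)-3,4-bis(hydroxymethyl)tetrahydrofuran, CNP0286218.5 | COc1cc([C@H]2O[C@@H](c3ccc(O)c(OC)c3)[C@@H](CO)[C@@H]2CO)ccc1O | target

Total step count: 7
Longest linear sequence: 7 steps (1 to 12); aldehyde 6 is bought and enters at step 4.

**Steps most likely to fail**

**Step 3.**
- What may go wrong: the cyclopropyl-substituted oxocarbenium ion, or the diester activated by TMSOTf, may open the three-membered ring towards the aryl-stabilised cation faster than hydride arrives.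
- Fallback, from 4 back to 5: the aldehyde is reduced with NaBH4 in MeOH-THF at −40 °C and quenched cold with acetic acid. This gives dimethyl (2S,3R)-2-(4-benzyloxy-3-methoxyphenyl)-3-(hydroxymethyl)cyclopropane-1,1-dicarboxylate F1.
- F1 is used at once, before it can lactonise, in an acid-catalysed imidate benzylation (benzyl 2,2,2-trichloroacetimidate, cat. TfOH, CH2Cl2-cyclohexane, 0 °C) to give 5. No cationic carbon is ever placed next to the ring.

**Step 4.**
- What may go wrong: the ion pair may separate to a free benzylic cation, which loses the inversion at C5. Lewis acid-promoted retro-aldol equilibration may also erode the 2,5-cis relation.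
- Fallback, from 1 back to 8: the donor is weakened to about the level of phenyl, where invertive opening is most dependable, by carrying the cyclopropane-side phenol as an ester.
- PivCl, Et3N and CH2Cl2 convert 1 into (E)-3-(3-methoxy-4-pivaloyloxyphenyl)prop-2-enal F2.
- The cyclopropanation of step 2 with 3 gives dimethyl (2S,3R)-3-formyl-2-(3-methoxy-4-pivaloyloxyphenyl)cyclopropane-1,1-dicarboxylate F3.
- The etherification of step 3 gives dimethyl (2S,3R)-3-(benzyloxymethyl)-2-(3-methoxy-4-pivaloyloxyphenyl)cyclopropane-1,1-dicarboxylate F4.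
- Annulation of F4 with 6 under Sn(OTf)2 (10 mol %, CH2Cl2, rt) gives dimethyl (2R,4R,5R)-2-(4-benzyloxy-3-methoxyphenyl)-4-(benzyloxymethyl)-5-(3-methoxy-4-pivaloyloxyphenyl)tetrahydrofuran-3,3-dicarboxylate F5.
- NaOMe in MeOH at 0 °C frees dimethyl (2R,4R,5R)-2-(4-benzyloxy-3-methoxyphenyl)-4-(benzyloxymethyl)-5-(4-hydroxy-3-methoxyphenyl)tetrahydrofuran-3,3-dicarboxylate F6.
- BnBr, K2CO3 and DMF then return 8.

**Step 5.**
- What may go wrong: at 150 °C the C3 ester enolate may expel the ring oxygen (cleavage of C2-O1), or the epimerisation may stop short of equilibrium.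
- Fallback, from 8 back to 10: the ester on the open face is saponified with KOH (1 equiv) in MeOH-THF-H2O. After acidification this gives (2R,3R,4R,5R)-2,5-bis(4-benzyloxy-3-methoxyphenyl)-4-(benzyloxymethyl)-3-(methoxycarbonyl)tetrahydrofuran-3-carboxylic acid F7.
- F7 decarboxylates as a malonic half ester at about 80 °C (cat. Cu2O, MeCN), far below the Krapcho temperature.
- The resulting mixture of 9 and 10 is then equilibrated with DBU in toluene at rt to give 10.

**Further compounds**

F1 | step 3 | dimethyl (2S,3R)-2-(4-benzyloxy-3-methoxyphenyl)-3-(hydroxymethyl)cyclopropane-1,1-dicarboxylate | COC(=O)C1(C(=O)OC)[C@H](c2ccc(OCc3ccccc3)c(OC)c2)[C@H]1CO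
F2 | step 4 | (E)-3-(3-methoxy-4-pivaloyloxyphenyl)prop-2-enal | COc1cc(/C=C/C=O)ccc1OC(=O)C(C)(C)C
F3 | step 4 | dimethyl (2S,3R)-3-formyl-2-(3-methoxy-4-pivaloyloxyphenyl)cyclopropane-1,1-dicarboxylate | COC(=O)C1(C(=O)OC)[C@H](c2ccc(OC(=O)C(C)(C)C)c(OC)c2)[C@H]1C=O
F4 | step 4 | dimethyl (2S,3R)-3-(benzyloxymethyl)-2-(3-methoxy-4-pivaloyloxyphenyl)cyclopropane-1,1-dicarboxylate | COC(=O)C1(C(=O)OC)[C@H](c2ccc(OC(=O)C(C)(C)C)c(OC)c2)[C@H]1COCc3ccccc3
F5 | step 4 | dimethyl (2R,4R,5R)-2-(4-benzyloxy-3-methoxyphenyl)-4-(benzyloxymethyl)-5-(3-methoxy-4-pivaloyloxyphenyl)tetrahydrofuran-3,3-dicarboxylate | COc1cc([C@H]2O[C@@H](c3ccc(OC(=O)C(C)(C)C)c(OC)c3)[C@@H](COCc4ccccc4)C2(C(=O)OC)C(=O)OC)ccc1OCc1ccccc1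
F6 | step 4 | dimethyl (2R,4R,5R)-2-(4-benzyloxy-3-methoxyphenyl)-4-(benzyloxymethyl)-5-(4-hydroxy-3-methoxyphenyl)tetrahydrofuran-3,3-dicarboxylate | COc1cc([C@H]2O[C@@H](c3ccc(O)c(OC)c3)[C@@H](COCc4ccccc4)C2(C(=O)OC)C(=O)OC)ccc1OCc1ccccc1
F7 | step 5 | (2R,3R,4R,5R)-2,5-bis(4-benzyloxy-3-methoxyphenyl)-4-(benzyloxymethyl)-3-(methoxycarbonyl)tetrahydrofuran-3-carboxylic acid | COc1cc([C@H]2O[C@@H](c3ccc(OCc4ccccc4)c(OC)c3)[C@@H](COCc4ccccc4)[C@@]2(C(=O)O)C(=O)OC)ccc1OCc1ccccc1
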